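Retrosynthesis: the four phenols are masked as MOM ethers (13). Ring C of 13 is then cut at C3–C4 and at O1–C2, leaving ring A as salicylaldehyde 8 and ring B as terminal arylacetylene 11. Their formulas add up exactly to that of 13.
Enabling feature: O1 sits on C8a, ortho to C4a, which carries C4. In 8 the free O1–H next to the formyl C4–H allows a five-membered O1–C8a–C4a–C4–Rh chelate for C–H activation. After C3–C4 coupling the same O1 faces C2, which is beta to C4=O and benzylic to ring B.
Aldehyde 8 is cut at C4–C4a (formylation), at C8a–O1 (borylation/oxidation) and at C6–C1'' (allylation), back to resorcinol and geranyl bromide. Every intermediate up to phenol 7 has a mirror plane, so the geranyl group can end only at C6, never at C8.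
Forward: ring A piece (steps 1–4), ring B piece from 5-hydroxyvanillin (steps 5–6), union and closure of ring C in one flask (step 7), release of the four phenols (step 8).
Stereochemistry: C2 (S) is set in step 7 by a chiral bifunctional thiourea during the oxa-Michael closure. The E alkene of the side chain comes with geranyl bromide and is never touched.

Key step: step 7

Assumption: one pseudo-enantiomer of the thiourea is taken to deliver the 2S series. No close analogue secures the sense of induction on this enone, and the pseudo-enantiomer is chosen by trial.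

Step 1
Reactants: 1 resorcinol
Product: 2 1,3-bis(methoxymethoxy)benzene
Conditions: MOMCl (2.5 equiv), K2CO3, acetone, reflux
Reagents that add atoms: chloromethyl methyl ether (MOMCl), COCCl
Why: Williamson-type acetal ether formation (MOM protection) should proceed cleanly on both phenols of the symmetric diol and installs the two groups that direct the next metalation.

Step 2
Reactants: 2 1,3-bis(methoxymethoxy)benzene; 3 geranyl bromide
Product: 5 2-geranyl-1,3-bis(methoxymethoxy)benzene, via aryllithium 4 (not isolated)
Conditions: n-BuLi, THF, 0 °C to rt; then CuBr·SMe2 (10 mol %), 3, −40 °C to rt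
Reagents that add atoms: n-butyllithium, [Li]CCCC (lithium of 4 only)
Why: Directed ortho-metalation should occur at C2 between the two cooperating OMOM groups, and copper-assisted SN2 allylation of 4 with the primary allylic bromide keeps the E alkene of 3.

Step 3
Reactants: 5 2-geranyl-1,3-bis(methoxymethoxy)benzene
Product: 7 4-geranyl-3,5-bis(methoxymethoxy)phenol, via arylboronate 6 (not isolated)
Conditions: [Ir(OMe)(cod)]2 (1.5 mol %), dtbpy (3 mol %), B2pin2 (0.6 equiv), THF, 60 °C; then 30% aq H2O2, aq NaOH, 0 °C
Reagents that add atoms: hydrogen peroxide, OO (the phenol oxygen); bis(pinacolato)diboron, CC1(C)OB(OC1(C)C)B1OC(C)(C)C(C)(C)O1 (boryl group of 6 only)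
Why: Iridium-catalysed aromatic C–H borylation is governed by sterics, and in this 1,2,3-trisubstituted arene only C5 has no ortho neighbour, while the trisubstituted alkenes are too hindered to insert, so alkaline peroxide oxidation of the boronate should place the oxygen para to geranyl (borylation/oxidation sequence).

Step 4
Reactants: 7 4-geranyl-3,5-bis(methoxymethoxy)phenol
Product: 8 3-geranyl-6-hydroxy-2,4-bis(methoxymethoxy)benzaldehyde
Conditions: MgCl2, Et3N, (CH2O)n, THF, reflux; dilute HCl work-up at 0 °C
Reagents that add atoms: paraformaldehyde (as formaldehyde), C=O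
Why: The Casnati–Skattebøl ortho-formylation runs through the magnesium phenoxide and attacks only ortho to the free OH, and since the two ortho positions are equivalent by symmetry and para is blocked, the CHO group should end next to the free oxygen (future O1) and remote from geranyl.

Step 5
Reactants: 9 3,4-dihydroxy-5-methoxybenzaldehyde (5-hydroxyvanillin)
Product: 10 3-methoxy-4,5-bis(methoxymethoxy)benzaldehyde
Conditions: MOMCl (2.5 equiv), K2CO3, acetone, reflux
Reagents that add atoms: chloromethyl methyl ether (MOMCl), COCCl
Why: MOM protection (Williamson-type) of the catechol should shield it from oxidation and from binding to rhodium, and the non-enolisable aldehyde is inert to carbonate.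

Step 6
Reactants: 10 3-methoxy-4,5-bis(methoxymethoxy)benzaldehyde
Product: 11 5-ethynyl-1-methoxy-2,3-bis(methoxymethoxy)benzene
Conditions: dimethyl (1-diazo-2-oxopropyl)phosphonate, K2CO3, MeOH, rt
Reagents that add atoms: dimethyl (1-diazo-2-oxopropyl)phosphonate (Ohira–Bestmann reagent), COP(=O)(OC)C(=[N+]=[N-])C(C)=O (its diazo carbon becomes the terminal alkyne carbon)
Why: The Ohira–Bestmann variant of the Seyferth–Gilbert homologation converts aryl aldehydes into terminal alkynes under mild carbonate conditions that MOM ethers tolerate.

Step 7
Reactants: 8 3-geranyl-6-hydroxy-2,4-bis(methoxymethoxy)benzaldehyde; 11 5-ethynyl-1-methoxy-2,3-bis(methoxymethoxy)benzene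
Product: 13 (2S)-6-geranyl-5,7-bis(methoxymethoxy)-2-[3-methoxy-4,5-bis(methoxymethoxy)phenyl]chroman-4-one, via chalcone 12 (not isolated)
Conditions: [Rh(OMe)(cod)]2 (2.5 mol %), 1,1'-bis(diphenylphosphino)ferrocene (5 mol %), toluene, 70 °C, slow addition of 11 (1.2 equiv); then 0 °C, N-[3,5-bis(trifluoromethyl)phenyl]thiourea of 9-amino-9-deoxy-epi-quinine or 9-amino-9-deoxy-epi-quinidine (15 mol %), whichever leads to the 2S series
Reagents that add atoms: none
Why: Proposed new method: the methoxide ligand deprotonates the only free phenol of 8, the resulting aryloxide of monovalent rhodium inserts into the adjacent formyl C–H bond to give a five-membered O1,C4-chelated acyl hydride of trivalent rhodium that is held back from decarbonylation, syn hydrometalation of 11 places rhodium on the terminal carbon, and C–C reductive elimination forms C3–C4 in (E)-chalcone 12. In the cold second stage the quinuclidine nitrogen of the added catalyst takes up the O1–H proton while its two thiourea N–H bonds bind the C4 carbonyl oxygen, O1 adds to C2 and closes ring C in a 6-endo-trig oxa-Michael mode, and the enol tautomerises to ketone 13. The closest known reaction types are the rhodium-catalysed tandem alkyne hydroacylation/oxo-Michael addition of salicylaldehydes, known with internal alkynes and an achiral fluoride trigger, and the cinchona thiourea-catalysed cyclisation of 2'-hydroxychalcones; new are their relay in one flask, the terminal arylacetylene and the doubly ortho-substituted aldehyde. C2 is the only new stereocentre and is controlled by the catalyst, whose ion-paired phenoxide and hydrogen-bonded carbonyl fix the enone in one chiral pocket so that O1 reaches one face of C2, while the base-free, apolar first stage keeps the uncatalysed closure slow. Three selectivities are needed: linear rather than branched insertion, secured by the terminal alkyne, the bulky acyl ligand and the wide-bite-angle diphosphine; alkyne rather than geranyl alkenes, secured because trisubstituted alkenes do not insert into the rhodium hydride; and closure to the 6-geranyl rather than the 8-geranyl isomer, secured because O5 is blocked as its MOM ether and O1 is the only free phenol.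

Step 8
Reactants: 13 (2S)-6-geranyl-5,7-bis(methoxymethoxy)-2-[3-methoxy-4,5-bis(methoxymethoxy)phenyl]chroman-4-one
Product: 14 (2S)-6-geranyl-5,7-dihydroxy-2-(3,4-dihydroxy-5-methoxyphenyl)chroman-4-one (target)
Conditions: conc. HCl (cat.), MeOH, 0 °C to rt, argon
Reagents that add atoms: none
Why: Acid-catalysed transacetalisation should turn the four aryl MOM ethers into dimethoxymethane under acid too dilute and too cold to protonate the trisubstituted alkenes, and C2 should hold because flavanones epimerise through base-induced ring opening, not under mild acid.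

Compound list
1 | resorcinol | Oc1cccc(O)c1 | starting material
2 | 1,3-bis(methoxymethoxy)benzene | COCOc1cccc(OCOC)c1 | intermediate
3 | geranyl bromide, (2E)-1-bromo-3,7-dimethylocta-2,6-diene | BrC/C=C(\C)CCC=C(C)C | starting material
4 | 2-lithio-1,3-bis(methoxymethoxy)benzene | [Li]c1c(OCOC)cccc1OCOC | intermediate
5 | 2-[(2E)-3,7-dimethylocta-2,6-dienyl]-1,3-bis(methoxymethoxy)benzene | COCOc1cccc(OCOC)c1C/C=C(\C)CCC=C(C)C | intermediate
6 | 2-[4-geranyl-3,5-bis(methoxymethoxy)phenyl]-4,4,5,5-tetramethyl-1,3,2-dioxaborolane | COCOc1cc(B2OC(C)(C)C(C)(C)O2)cc(OCOC)c1C/C=C(\C)CCC=C(C)C | intermediate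
7 | 4-geranyl-3,5-bis(methoxymethoxy)phenol | COCOc1cc(O)cc(OCOC)c1C/C=C(\C)CCC=C(C)C | intermediate
8 | 3-geranyl-6-hydroxy-2,4-bis(methoxymethoxy)benzaldehyde | O=Cc1c(O)cc(OCOC)c(C/C=C(\C)CCC=C(C)C)c1OCOC | intermediate
9 | 3,4-dihydroxy-5-methoxybenzaldehyde (5-hydroxyvanillin) | COc1cc(C=O)cc(O)c1O | starting material
10 | 3-methoxy-4,5-bis(methoxymethoxy)benzaldehyde | COc1cc(C=O)cc(OCOC)c1OCOC | intermediate
11 | 5-ethynyl-1-methoxy-2,3-bis(methoxymethoxy)benzene | COc1cc(C#C)cc(OCOC)c1OCOC | intermediate
12 | (E)-1-[3-geranyl-6-hydroxy-2,4-bis(methoxymethoxy)phenyl]-3-[3-methoxy-4,5-bis(methoxymethoxy)phenyl]prop-2-en-1-one | COc1cc(/C=C/C(=O)c2c(O)cc(OCOC)c(C/C=C(\C)CCC=C(C)C)c2OCOC)cc(OCOC)c1OCOC | intermediate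
13 | (2S)-6-geranyl-5,7-bis(methoxymethoxy)-2-[3-methoxy-4,5-bis(methoxymethoxy)phenyl]chroman-4-one | COc1cc([C@@H]2CC(=O)c3c(cc(OCOC)c(C/C=C(\C)CCC=C(C)C)c3OCOC)O2)cc(OCOC)c1OCOC | intermediate
14 | (2S)-6-geranyl-5,7-dihydroxy-2-(3,4-dihydroxy-5-methoxyphenyl)chroman-4-one | COc1cc([C@@H]2CC(=O)c3c(cc(O)c(C/C=C(\C)CCC=C(C)C)c3O)O2)cc(O)c1O | target

Total step count: 8. Longest linear sequence: 6 (steps 1, 2, 3, 4, 7, 8).

Steps most likely to fail

**Step 7** is most at risk. The chalcone may already close without catalyst control during the warm first stage. Facial discrimination may be weak on an enone that has no second activating group. Loss of CO from the hindered acyl rhodium hydride or branched insertion may also lower the throughput. The fallback uses known chemistry only and takes the stereochemistry from a kinetic resolution instead of the ring closure.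
- It sets out from 8 and 11. These are joined by the established tandem hydroacylation/oxo-Michael protocol ([RhCl(cod)]2, 1,1'-bis(diphenylphosphino)ferrocene, Na2CO3, toluene, then CsF) to give the racemic tetra-MOM flavanone F1.
- Noyori-type asymmetric transfer hydrogenation with [RhCl(C5Me5){(R,R)-TsDPEN}] and HCO2H/Et3N in EtOAc should reduce only the 2R enantiomer to the cis-(2R,4R)-flavan-4-ol F2.
- The unreacted 2S ketone is separated by chromatography, and the route is rejoined at 13.

**Step 8** is second. The acid may drive addition of the freed O5 or O7 phenol to the neighbouring C2''=C3'' alkene, closing a chroman. Slow opening and reclosure of ring C may erode C2. The fallback replaces Brønsted acid solvolysis by a protecting-group exchange.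
- It sets out from 13. TESOTf and 2,2'-bipyridyl in MeCN at 0 °C should convert the four aryl MOM ethers directly into the tetrakis(triethylsilyl) ether F3.
- Et3N·3HF in THF then desilylates F3 under buffered, nearly neutral conditions, and the route is rejoined at 14.

**Step 3** is third. The geranyl chain may undergo hydroboration, vinylic or allylic borylation, or alkene migration by iridium hydride species. The fallback changes the order of events so that no alkene ever meets iridium.
- It sets out from 2, which is borylated under the same catalyst to the arylboronate F4 and oxidised to 3,5-bis(methoxymethoxy)phenol F5.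
- TIPSCl/imidazole gives the silyl ether F6. Its bulky, non-directing OTIPS group leaves the position between the two OMOM groups as the only doubly activated site for n-BuLi, giving the aryllithium F7.
- Allylation with 3 gives the geranylated silyl ether F8, TBAF removes the silyl group, and the route is rejoined at 7.

Further compounds
F1 | step 7 | racemic 6-geranyl-5,7-bis(methoxymethoxy)-2-[3-methoxy-4,5-bis(methoxymethoxy)phenyl]chroman-4-one | COc1cc(C2CC(=O)c3c(cc(OCOC)c(C/C=C(\C)CCC=C(C)C)c3OCOC)O2)cc(OCOC)c1OCOC
F2 | step 7 | (2R,4R)-6-geranyl-5,7-bis(methoxymethoxy)-2-[3-methoxy-4,5-bis(methoxymethoxy)phenyl]chroman-4-ol | COc1cc([C@H]2C[C@@H](O)c3c(cc(OCOC)c(C/C=C(\C)CCC=C(C)C)c3OCOC)O2)cc(OCOC)c1OCOC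
F3 | step 8 | (2S)-6-geranyl-2-[3-methoxy-4,5-bis(triethylsilyloxy)phenyl]-5,7-bis(triethylsilyloxy)chroman-4-one | COc1cc([C@@H]2CC(=O)c3c(cc(O[Si](CC)(CC)CC)c(C/C=C(\C)CCC=C(C)C)c3O[Si](CC)(CC)CC)O2)cc(O[Si](CC)(CC)CC)c1O[Si](CC)(CC)CC
F4 | step 3 | 2-[3,5-bis(methoxymethoxy)phenyl]-4,4,5,5-tetramethyl-1,3,2-dioxaborolane | COCOc1cc(OCOC)cc(B2OC(C)(C)C(C)(C)O2)c1
F5 | step 3 | 3,5-bis(methoxymethoxy)phenol | COCOc1cc(O)cc(OCOC)c1
F6 | step 3 | [3,5-bis(methoxymethoxy)phenoxy]triisopropylsilane | COCOc1cc(O[Si](C(C)C)(C(C)C)C(C)C)cc(OCOC)c1
F7 | step 3 | [4-lithio-3,5-bis(methoxymethoxy)phenoxy]triisopropylsilane | [Li]c1c(OCOC)cc(O[Si](C(C)C)(C(C)C)C(C)C)cc1OCOC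
F8 | step 3 | [4-geranyl-3,5-bis(methoxymethoxy)phenoxy]triisopropylsilane | COCOc1cc(O[Si](C(C)C)(C(C)C)C(C)C)cc(OCOC)c1C/C=C(\C)CCC=C(C)C
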